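**Retrosynthetic overview**
- Target ⇒ (fluoride desilylation) ring B bis-silyl flavan ⇒ O1–C2 disconnection to a racemic 1-(2,4-disilyloxyphenyl)-3-(2-hydroxyaryl)propan-1-ol; a chiral-acid-catalysed, enantioconvergent cyclodehydration closes ring C and sets C2.
- That carbinol ⇒ C2–C1' disconnection: 2,4-bis(silyloxy)phenyl Grignard reagent (from 4-bromoresorcinol) plus a chroman-2-ol.
- The chroman-2-ol ⇒ osthole, which already carries ring A, the 7-methoxy group, the 8-prenyl chain and C2–C4; it needs only allylic hydroxylation and a tandem 1,4/1,2 reduction.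
- Ring order: rings A and B are bought, the coumarin pyranone is opened, and ring C is the only ring made, in the last step.

Assumption: osthole is taken as a cheap commercial natural-product feedstock, and the catalyst antipode in step 5 is whichever experiment shows to give the (2S) series.

**Step 1**
Reactants: 1 osthole, 7-methoxy-8-(3-methylbut-2-enyl)-2H-chromen-2-one
Product: 2 8-[(E)-4-hydroxy-3-methylbut-2-enyl]-7-methoxy-2H-chromen-2-one
Conditions: SeO2 (30 mol%), t-BuOOH (2.5 equiv), salicylic acid (10 mol%), CH2Cl2, rt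
Reagents that add atoms: selenium dioxide, O=[Se]=O (catalytic oxygen carrier); tert-butyl hydroperoxide, CC(C)(C)OO (terminal oxygen source)
Why: Riley-type allylic hydroxylation (SeO2 ene reaction at the more substituted alkene carbon, then [2,3]-sigmatropic shift) attacks the prenyl methyl group trans to the chain, so the primary alcohol forms with E geometry while the coumarin and aryl ether are inert.

**Step 2**
Reactants: 2 8-[(E)-4-hydroxy-3-methylbut-2-enyl]-7-methoxy-2H-chromen-2-one
Product: 5 8-[(E)-4-hydroxy-3-methylbut-2-enyl]-7-methoxychroman-2-ol (racemic lactol in equilibrium with its open hydroxy-aldehyde form), via dihydrocoumarin silyl ether 3 (not isolated), via bis-silyl lactol 4 (not isolated)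
Conditions: Cu(OAc)2·H2O (3 mol%), (R)-DTBM-SEGPHOS (3 mol%), HSiMe(OEt)2 (4 equiv), toluene, 0 °C → rt; then aq. K2CO3, THF
Reagents that add atoms: none
Why: Ligated copper hydride adds hydride 1,4 to the coumarin, the substrate's own primary hydroxyl protonates the copper enolate (ending as a silyl ether), and the resulting aryl lactone, an activated ester, is hydrosilylated once to a silyl acetal that resists further reduction; this tandem 1,4/1,2 reduction is known for 4-substituted coumarins, leaves the isolated trisubstituted alkene alone, and the lactol carbon needs no stereocontrol.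

**Step 3**
Reactants: 6 4-bromoresorcinol (4-bromobenzene-1,3-diol)
Product: 7 1-bromo-2,4-bis(triisopropylsilyloxy)benzene
Conditions: TIPSCl (2.4 equiv), imidazole (5 equiv), DMF, 40 °C
Reagents that add atoms: chlorotriisopropylsilane, CC(C)[Si](Cl)(C(C)C)C(C)C
Why: Imidazole-promoted silylation of both phenols (Corey protocol); the bulky triisopropylsilyl groups resist silyl migration next to the aryl–magnesium bond and the later alkoxide, and survive the acid of step 5.

**Step 4**
Reactants: 5 8-[(E)-4-hydroxy-3-methylbut-2-enyl]-7-methoxychroman-2-ol; 7 1-bromo-2,4-bis(triisopropylsilyloxy)benzene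
Product: 9 racemic 1-[2,4-bis(triisopropylsilyloxy)phenyl]-3-[2-hydroxy-3-[(E)-4-hydroxy-3-methylbut-2-enyl]-4-methoxyphenyl]propan-1-ol, via aryl Grignard reagent 8 (not isolated)
Conditions: 7 (3.4 equiv), Mg, LiCl, THF, 40 °C; then 5, THF, 0 °C → rt; then H2O
Reagents that add atoms: none
Why: Grignard addition to the hydroxy-aldehyde tautomer of a chroman-2-ol: two equivalents of 8 are spent deprotonating the lactol and allylic hydroxyls, the magnesium phenoxide–aldehyde takes up the third, and the carbinol centre is left racemic on purpose because step 5 erases it.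

**Step 5**
Reactants: 9 racemic 1-[2,4-bis(triisopropylsilyloxy)phenyl]-3-[2-hydroxy-3-[(E)-4-hydroxy-3-methylbut-2-enyl]-4-methoxyphenyl]propan-1-ol
Product: 11 morusyunnansin E, 4-[(2S)-8-[(E)-4-hydroxy-3-methylbut-2-enyl]-7-methoxychroman-2-yl]benzene-1,3-diol, via bis-silyl (2S)-flavan 10 (not isolated)
Conditions: 3,3'-bis(2,4,6-triisopropylphenyl)-BINOL N-triflyl phosphoramide (5 mol%, the antipode that furnishes the (2S)-flavan), 5 Å MS, toluene (0.02 M), –40 °C; then THF, AcOH (3 equiv), TBAF (2.5 equiv), 0 °C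
Reagents that add atoms: none
Why: Proposed new method: enantioconvergent Brønsted-acid-catalysed cyclodehydration, in which the chiral N-triflyl phosphoramide protonates the doubly oxygen-activated secondary benzylic hydroxyl of racemic 9, water leaves, and both enantiomers converge on one planar benzylic cation (a single geometry, because the chain turns away from the 2-silyloxy group) held as a contact ion pair in the chiral pocket while the ring A phenol, hydrogen-bonded to the phosphoramide oxygen, closes ring C on one face to set C2 as (S), the primary allylic alcohol and the trisubstituted alkene being far harder to ionise or protonate at –40 °C; the closest known reaction types are the chiral N-triflyl phosphoramide-catalysed intramolecular allylic etherification of phenols through allyl-cation contact ion pairs (giving 2H-chromenes) and the racemic acid-mediated cyclodehydration of 1-aryl-3-(2-hydroxyphenyl)propan-1-ols to flavans, and what is new is stereocontrol at a non-allylic benzylic cation on a saturated tether; buffered fluoride then removes both silyl groups without touching C2.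

**Compound list**
1 | osthole, 7-methoxy-8-(3-methylbut-2-enyl)-2H-chromen-2-one | COc1ccc2c(c1CC=C(C)C)OC(=O)C=C2 | starting material
2 | 8-[(E)-4-hydroxy-3-methylbut-2-enyl]-7-methoxy-2H-chromen-2-one | COc1ccc2c(c1C/C=C(\C)CO)OC(=O)C=C2 | intermediate
3 | 8-[(E)-4-[diethoxy(methyl)silyl]oxy-3-methylbut-2-enyl]-7-methoxychroman-2-one | COc1ccc2c(c1C/C=C(\C)CO[Si](C)(OCC)OCC)OC(=O)CC2 | intermediate
4 | 2-[diethoxy(methyl)silyl]oxy-8-[(E)-4-[diethoxy(methyl)silyl]oxy-3-methylbut-2-enyl]-7-methoxychroman (racemic) | COc1ccc2c(c1C/C=C(\C)CO[Si](C)(OCC)OCC)OC(O[Si](C)(OCC)OCC)CC2 | intermediate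
5 | 8-[(E)-4-hydroxy-3-methylbut-2-enyl]-7-methoxychroman-2-ol (racemic lactol) | COc1ccc2c(c1C/C=C(\C)CO)OC(O)CC2 | intermediate
6 | 4-bromoresorcinol | Oc1ccc(Br)c(O)c1 | starting material
7 | 1-bromo-2,4-bis(triisopropylsilyloxy)benzene | CC(C)[Si](Oc1ccc(Br)c(O[Si](C(C)C)(C(C)C)C(C)C)c1)(C(C)C)C(C)C | intermediate
8 | [2,4-bis(triisopropylsilyloxy)phenyl]magnesium bromide | CC(C)[Si](Oc1ccc([Mg]Br)c(O[Si](C(C)C)(C(C)C)C(C)C)c1)(C(C)C)C(C)C | intermediate
9 | racemic 1-[2,4-bis(triisopropylsilyloxy)phenyl]-3-[2-hydroxy-3-[(E)-4-hydroxy-3-methylbut-2-enyl]-4-methoxyphenyl]propan-1-ol | COc1ccc(CCC(O)c2ccc(O[Si](C(C)C)(C(C)C)C(C)C)cc2O[Si](C(C)C)(C(C)C)C(C)C)c(O)c1C/C=C(\C)CO | intermediate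
10 | (2S)-2-[2,4-bis(triisopropylsilyloxy)phenyl]-8-[(E)-4-hydroxy-3-methylbut-2-enyl]-7-methoxychroman | COc1ccc2c(c1C/C=C(\C)CO)O[C@H](c1ccc(O[Si](C(C)C)(C(C)C)C(C)C)cc1O[Si](C(C)C)(C(C)C)C(C)C)CC2 | intermediate
11 | morusyunnansin E, 4-[(2S)-8-[(E)-4-hydroxy-3-methylbut-2-enyl]-7-methoxychroman-2-yl]benzene-1,3-diol | COc1ccc2c(c1C/C=C(\C)CO)O[C@H](c1ccc(O)cc1O)CC2 | target

**Step count**
Total: 5 steps. Longest linear sequence: 4 steps (1 → 2 → 5 → 9 → 11; step 3 makes the ring B fragment).

**Three steps most likely to fail**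

Step 5 (the new cyclodehydration). The risks are low enantioselectivity from a loose ion pair, E1 loss to the 1,3-diarylpropene, and re-ionisation of 10. The fallback uses known chemistry only, sets out from 1 and comes back at 10. Osthole 1 is conjugate-reduced with [(Ph3P)CuH]6 in wet toluene to 7-methoxy-8-(3-methylbut-2-enyl)chroman-2-one F1. Grignard reagent 8 (1.1 equiv, THF, –78 °C) opens the lactone to the keto-phenol 1-[2,4-bis(triisopropylsilyloxy)phenyl]-3-[2-hydroxy-4-methoxy-3-(3-methylbut-2-enyl)phenyl]propan-1-one F2; the ortho silyloxy group blocks a second addition. CBS reduction ((S)-2-methyl-CBS-oxazaborolidine, BH3·SMe2, THF, –20 °C) gives (1R)-1-[2,4-bis(triisopropylsilyloxy)phenyl]-3-[2-hydroxy-4-methoxy-3-(3-methylbut-2-enyl)phenyl]propan-1-ol F3. Mitsunobu etherification (PPh3, DIAD, THF, 0 °C, high dilution) closes ring C with inversion to (2S)-2-[2,4-bis(triisopropylsilyloxy)phenyl]-7-methoxy-8-(3-methylbut-2-enyl)chroman F4. The prenyl group is carried through this sequence because a free primary allylic alcohol would compete in the Mitsunobu step. SeO2/t-BuOOH as in step 1 then hydroxylates the E-methyl group to give 10, which is desilylated as in the second stage of step 5.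

Step 2 (tandem copper hydride reduction). It may stop at the dihydrocoumarin, over-reduce to the diol, or stall on the free hydroxyl. The fallback sets out from 2 and comes back at 5. Mg turnings in MeOH (0 °C → rt) reduce the conjugated double bond by electron transfer and open the lactone to methyl 3-[2-hydroxy-3-[(E)-4-hydroxy-3-methylbut-2-enyl]-4-methoxyphenyl]propanoate F5. DIBAL-H (3.2 equiv, CH2Cl2, –78 °C) reduces the ester to the aldehyde, which closes to lactol 5 on work-up.

Step 4 (arylation of the unprotected lactol). The risks are enolisation or aldol of the phenoxide–aldehyde, O-to-O silyl migration in the secondary magnesium alkoxide, and sluggish addition of the hindered reagent. The fallback brings the aryl group in at the lactone oxidation level, sets out from 2 and comes back at 9. [(Ph3P)CuH]6 in wet toluene reduces 2 to 8-[(E)-4-hydroxy-3-methylbut-2-enyl]-7-methoxychroman-2-one F6. Grignard reagent 8 (2.2 equiv, THF, –78 °C) opens it to 1-[2,4-bis(triisopropylsilyloxy)phenyl]-3-[2-hydroxy-3-[(E)-4-hydroxy-3-methylbut-2-enyl]-4-methoxyphenyl]propan-1-one F7. NaBH4 in MeOH at 0 °C gives racemic 9.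

**Further compounds**
F1 | step 5 | 7-methoxy-8-(3-methylbut-2-enyl)chroman-2-one | COc1ccc2c(c1CC=C(C)C)OC(=O)CC2
F2 | step 5 | 1-[2,4-bis(triisopropylsilyloxy)phenyl]-3-[2-hydroxy-4-methoxy-3-(3-methylbut-2-enyl)phenyl]propan-1-one | COc1ccc(CCC(=O)c2ccc(O[Si](C(C)C)(C(C)C)C(C)C)cc2O[Si](C(C)C)(C(C)C)C(C)C)c(O)c1CC=C(C)C
F3 | step 5 | (1R)-1-[2,4-bis(triisopropylsilyloxy)phenyl]-3-[2-hydroxy-4-methoxy-3-(3-methylbut-2-enyl)phenyl]propan-1-ol | COc1ccc(CC[C@@H](O)c2ccc(O[Si](C(C)C)(C(C)C)C(C)C)cc2O[Si](C(C)C)(C(C)C)C(C)C)c(O)c1CC=C(C)C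
F4 | step 5 | (2S)-2-[2,4-bis(triisopropylsilyloxy)phenyl]-7-methoxy-8-(3-methylbut-2-enyl)chroman | COc1ccc2c(c1CC=C(C)C)O[C@H](c1ccc(O[Si](C(C)C)(C(C)C)C(C)C)cc1O[Si](C(C)C)(C(C)C)C(C)C)CC2
F5 | step 2 | methyl 3-[2-hydroxy-3-[(E)-4-hydroxy-3-methylbut-2-enyl]-4-methoxyphenyl]propanoate | COC(=O)CCc1ccc(OC)c(C/C=C(\C)CO)c1O
F6 | step 4 | 8-[(E)-4-hydroxy-3-methylbut-2-enyl]-7-methoxychroman-2-one | COc1ccc2c(c1C/C=C(\C)CO)OC(=O)CC2
F7 | step 4 | 1-[2,4-bis(triisopropylsilyloxy)phenyl]-3-[2-hydroxy-3-[(E)-4-hydroxy-3-methylbut-2-enyl]-4-methoxyphenyl]propan-1-one | COc1ccc(CCC(=O)c2ccc(O[Si](C(C)C)(C(C)C)C(C)C)cc2O[Si](C(C)C)(C(C)C)C(C)C)c(O)c1C/C=C(\C)CO
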